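Think of a neighbour of this flask, charged with more initiator: what you watch there and here is the same thing, how many chains get begun.

free monomer 2.6 M; initiator 26 mM; impurity 8.3 mM; time 10 min

    initiator + impurity → spent initiator A (k1 = 620 L mol⁻¹ s⁻¹)
    free monomer + initiator → living end + monomer in chains (k2 = 0.010 L mol⁻¹ s⁻¹)
    free monomer + initiator → spent initiator B (k3 = 0.026 L mol⁻¹ s⁻¹)
    free monomer + living end → monomer in chains + living end, rate k4*[living end]*[free monomer] (k4 = 0.45 L mol⁻¹ s⁻¹)

* whether the average number of monomer units in a chain (chains begun, living or dead) reaches 200 by 10 min (yes / no)
* average number of monomer units in a chain (chains begun, living or dead) at 10 min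

- **First instant.** You start with initiator meeting impurity. Impurity consumes initiator at 5.15 s⁻¹ per initiator, and free monomer at 0.0936 s⁻¹, so the impurity takes its 8.3 mM of initiator first. That leaves 17.7 mM.
- **First seconds.** The remaining initiator has a half-life of 7.41 s against free monomer. It divides between two steps, and a share of 27.8% begins a chain while the rest becomes spent initiator B.
- **The quantity to carry.** The chain count, the initiator left after the impurity times that share, is 4.92 mM. No step in this flask removes a living end, so this count stays.
- **Middle.** Free monomer now decays pseudo-first-order on the living ends, with a half-life of 5.22 min. That is far longer than the initiator's half-life, so treat the two stages separately.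
- **End.** My own reckoning counts the free monomer reacted since the start as monomer in chains on those chains. It leaves 0.689 M of free monomer at 10 min and gives 389 units per chain, so I say yes, as this exceeds 200.
- **Forecast.** The forecast answers yes with 384 units, “well past 200”. Its number is lower than mine.
- **Result.** The flask gives yes and 384 units, and it reaches the wanted length at 3.77 min, with 38.3% of the free monomer reacted.
- **What to watch.** In this flask the slowest mode has a half-life of 5.22 min at 10.0 min, shorter than the run of 10 min, and 27.0% of the free monomer stands at 10.0 min. In the flask with twice the initiator the chain count becomes 12.1 mM in place of 4.92 mM, which reckons to 206 units, and that flask gives 203.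

All constants were drawn at random within sensible limits; what happens was integrated by code.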